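Late in the alpha run, which is this same flask followed up to 80.0 min, side product holds 53.6% of the charge and target 3.1%, so we ask where the substrate is heading and how fast.

- alpha: substrate 0.20 M; the very flask that is asked about, followed so far
- flask: substrate 0.20 M; time 2.5 h

alpha run (percent of the substrate charged)

| time / min | target / % | substrate / % | side product / % |
|---|---|---|---|
| 6.00 | 6.2 | 86.2 | 7.6 |
| 12.0 | 6.4 | 79.1 | 15.2 |
| 20.0 | 4.2 | 70.9 | 24.2 |
| 40.0 | 2.5 | 58.4 | 38.1 |
| 80.0 | 3.1 | 43.6 | 53.6 |

(readings scatter by 0.5 percentage points)

- in percentages every species weighs as the substrate in it: one target counts as two
- in percentages every species weighs as the substrate in it: one side product counts as three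

- target present at 2.5 h, in percent of the substrate charged
- substrate present at 2.5 h, in percent of the substrate charged
- side product present at 2.5 h, in percent of the substrate charged

Turn the question round. For substrate to stall at an end state near its last reading, its fall in the alpha run must have stopped by then. Yet between 40.0 min and 80.0 min it lost 15 percentage points, against a scatter of 0.5 points. So we take the end state as still far off and ask only for the pace.

In the alpha readings, one over the substrate fraction climbs at 0.0151 min⁻¹ from 20.0 min to 40.0 min, then at 0.0145 min⁻¹ up to 80.0 min, and across both windows at 0.0147 min⁻¹. This rise per minute, the reciprocal clock, is a reading of the apparent second-order rate constant times the charge.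

Run on for 70.0 min past the last reading, the clock gives us substrate 30.1%. With target held at its last reading, side product takes the balance, 66.8%.

The forecast reasons: “Substrate loss looks second order at late times”. It prints target 3%, substrate 31% and side product 66%, its substrate standing higher than ours.

The flask gives target 1.26%, substrate 33.7% and side product 65.0%, within the tolerance of the forecast.

    2 substrate ⇌ target (K = 0.330 L mol⁻¹, k = 0.00160 L mol⁻¹ s⁻¹)
    substrate + target → side product (k = 0.0150 L mol⁻¹ s⁻¹)

From the last alpha reading to the flask's value at 2.5 h the reciprocal rose at 0.00962 min⁻¹, slower than the clock, so our 30.1% lies under the substrate found. On the neighbour, the same charge read at 4.0 h, the same clock gives substrate 21.5%. That neighbour holds substrate 26.8%.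

(Readings and results were generated by integration for an exercise; scatter was added.)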